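Late in the epsilon run target climbs slowly, and the flasks below are asked about at 6.0 h, with two earlier runs to go on.

| setting | theta | epsilon | alder | oak | larch | ash | birch | maple |
|---|---|---|---|---|---|---|---|---|
| substrate | 0.065 M | 0.70 M | 0.050 M | 0.12 M | 0.30 M | 0.40 M | 0.20 M | 0.60 M |
| remark | run made earlier | run made earlier |  |  |  |  |  |  |
| time |  |  | 6.0 h | 6.0 h | 6.0 h | 6.0 h | 6.0 h | 6.0 h |

| run | time / h | target / % |
|---|---|---|
| theta | 0.250 | 10.3 |
| theta | 0.500 | 20.4 |
| theta | 1.33 | 42.7 |
| theta | 3.00 | 63.8 |
| epsilon | 0.417 | 12.2 |
| epsilon | 1.00 | 20.5 |
| epsilon | 2.00 | 22.8 |
| epsilon | 3.00 | 25.2 |

(standard deviation of a reading: 1 percentage point)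

1. ranking by amount of target, in percent of the substrate charged, from high to low, at 6.0 h (alder / oak / larch / ash / birch / maple)
2. the amount of target, in percent of the substrate charged of the flask you put first, at 6.0 h
3. the amount of target, in percent of the substrate charged of the flask you put last, at 6.0 h

- in percentages every species weighs as the substrate in it: one side product counts as two
- what may be going on: substrate -> target; substrate + target -> side product

If substrate gives target and substrate plus target gives side product (a consecutive-competitive scheme), both rates carry the substrate concentration, so it cancels from their ratio and target concentration remains. Dividing one rate by the other and integrating until substrate is used up gives, for a charge S, an end target P and a ceiling C, the relation 1 − P/C = exp[−(S + P)/(2C)].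

The last epsilon reading, which rose by 2.4 percentage points in its final hour, is read as nearly the end and stands for 0.176 M of target. Taking C equal to that as a first guess gives 0.192 M, and a second pass gives 0.197 M for the ceiling concentration, the target level at which target is lost as fast as it forms.

A larger charge meets the same ceiling, so this reckoning ranks the flasks by charge, lowest first, from alder at 0.050 M to maple at 0.60 M. Its end values are 28.2% for maple and 81.0% for alder. Alder should stop short of its end at the asked time: the first theta reading gives a rate constant of 0.412 /h, and the first step by itself would leave 8.44% of alder's substrate.

The forecast gives alder > oak > birch > larch > ash > maple, with 78% and 28%, on the ground that “Percent yield falls steadily with loading”.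

The flasks give alder > oak > birch > larch > ash > maple, with 77.9% in alder and 28.0% in maple.

    substrate → target (k = 0.00764 /min)
    substrate + target → side product (k = 0.0389 /M/min)

Maple's target moves by 5 points at a charge of 0.473 M or 0.776 M. Alder has not come to rest at 6.00 h: 4.3% of its charge is still substrate, and ten times the time takes its target from 77.9% to 80.7%. Maple, with 0.81% of its charge still substrate, goes from 28.0% to 28.1% over the same stretch. The ceiling of 0.197 M gives an end of 71.9% for a neighbour like alder with 0.085 M of substrate, which at 6.00 h holds 69.9% target and 3.4% substrate.

The runs are simulated from invented constants, and the scatter is random.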